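**Plan**

1. Retrosynthesis: the three acetates and the C12 hydroxyl go back to silyl ethers, the C5 ester to a C5≡C6 alkyne (C5–C16 cut), and C8–OH/C17–H to an 8,17-epoxy lactone built from a C7 alcohol and a C8 isopropenyl group (O7–C19 cut).
2. Key cut C7–C8: in the ten-membered ring (C1–C10) the lactone atoms O, C19 and C17 span the C7–C8 bond and C7 sits next to C5/C6, so the carbocycle is the [2,3]-Wittig contraction product of a 13-membered allyl (C19–C17=C8) propargyl (C7–C6≡C5) ether.
3. That ether ring is cut at C5≡C6 (alkyne metathesis), C8–C9 (alkenylchromium addition) and C2–C3 (Grignard addition), leaving ring A with one-carbon stubs on C1 and C10.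
4. Forward order: ring A is there from the start (2-allyl-2-methylcyclohexane-1,3-dione) and is functionalised first; then the C2 and C9 arms; then the 13-membered ring closes and contracts to the ten-membered ring; the γ-lactone comes last.
5. Stereochemistry: C1/C14 yeast desymmetrisation; C10/C11 hydroxyl-directed hydrogenation; C12 bulky hydride; C2 CBS reduction; C9 Felkin–Anh addition; C7 the Wittig step; C8 hydroxyl-directed epoxidation; C17 equilibration.

Key step: step 26

Remark: positions use briarane numbering (ten-membered ring C1–C10; ring A C1, C10–C14; lactone C7–O–C19–C17–C8; methyls C15, C18, C20; ester carbon C16).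
Remark: centres formed as mixtures and erased or corrected later (C11 in 7, C10 in 13, C2 in 23, C17 in 39–43 and 49) are left undefined in the SMILES.
Remark: in the yeast reduction sucrose is taken as the stoichiometric reductant.

**Route**

Step 1
Reactants: 1 2-methylcyclohexane-1,3-dione; 2 allyl bromide
Product: 3 2-allyl-2-methylcyclohexane-1,3-dione
Conditions: NaOH (1 M aq), rt
Reagents that add atoms: none
Why: Enolate C-alkylation (SN2) of the cyclic 1,3-dione creates the quaternary C1 with the C15 methyl and an allyl group whose inner carbon becomes C2.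

Step 2
Reactants: 3 2-allyl-2-methylcyclohexane-1,3-dione
Product: 4 (2S,3S)-2-allyl-3-hydroxy-2-methylcyclohexan-1-one
Conditions: baker's yeast, sucrose, H2O, 30 °C
Reagents that add atoms: none
Why: Yeast reduction of this prochiral dione is a known enzymatic desymmetrisation that reduces one enantiotopic carbonyl from one face, which should fix C14 and the quaternary C1 together with the hydroxyl cis to the allyl arm.

Step 3
Reactants: 4 ketol
Product: 5 (2S,3S)-2-allyl-2-methyl-3-(triethylsilyloxy)cyclohexan-1-one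
Conditions: Et3SiCl, imidazole, DMF, rt
Reagents that add atoms: chlorotriethylsilane CC[Si](Cl)(CC)CC
Why: Silyl ether formation protects the C14 hydroxyl through the enolate, organolithium and chromate steps.

Step 4
Reactants: 5 allyl ketone
Product: 6 (2S,3S)-2-methyl-2-[(E)-prop-1-enyl]-3-(triethylsilyloxy)cyclohexan-1-one
Conditions: RuHCl(CO)(PPh3)3 (2 mol%), toluene, 80 °C
Reagents that add atoms: none
Why: Ruthenium hydride-catalysed alkene isomerisation (hydrometalation, β-hydride elimination) moves the double bond next to C1 so that later ozonolysis leaves exactly one carbon (C2) on C1.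

Step 5
Reactants: 6 propenyl ketone
Product: 7 (2S,3S)-2,6-dimethyl-2-[(E)-prop-1-enyl]-3-(triethylsilyloxy)cyclohexan-1-one (C11 epimers)
Conditions: LiN(i-Pr)2, THF, −78 °C; MeI, −78 → 0 °C
Reagents that add atoms: iodomethane CI
Why: Alkylation of the only possible lithium enolate (C1 is quaternary) introduces the C20 methyl at C11; its configuration is irrelevant because C11 becomes sp2 in the next step.

Step 6
Reactants: 7 α-methyl ketone
Product: 9 (5S,6S)-2,6-dimethyl-6-[(E)-prop-1-enyl]-5-(triethylsilyloxy)cyclohex-2-en-1-one, via trimethylsilyl enol ether 8 (not isolated)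
Conditions: LiN(i-Pr)2, Me3SiCl, THF, −78 → 0 °C; Pd(OAc)2, MeCN, rt
Reagents that add atoms: chlorotrimethylsilane C[Si](C)(C)Cl (silicon stays in 8 only)
Why: Saegusa–Ito oxidation, in which the tetrasubstituted silyl enol ether is palladated at C11 and β-hydride elimination towards the ring methylene C12 gives the conjugated enone.

Step 7
Reactants: 10 (tributylstannyl)methanol
Product: 11 tributyl[(4-methoxybenzyloxy)methyl]stannane
Conditions: NaH, THF–DMF, 0 °C; 4-methoxybenzyl chloride, Bu4NI (cat.), rt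
Reagents that add atoms: 4-methoxybenzyl chloride COc1ccc(CCl)cc1
Why: Williamson etherification gives the precursor of a protected hydroxymethyl anion.

Step 8
Reactants: 9 enone; 11 stannane
Product: 13 tertiary allylic alcohol carrying CH2O-PMB on C10 (C10 epimers), via lithium reagent 12 (not isolated)
Conditions: 11, n-BuLi, THF, −78 °C; then 9, −78 °C; H2O
Reagents that add atoms: n-butyllithium [Li]CCCC (lithium stays in 12 only)
Why: Tin–lithium exchange gives an α-alkoxymethyllithium that adds 1,2 to the hindered enone carbonyl and bonds C9 to C10; the carbinol centre is planarised in the next step.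

Step 9
Reactants: 13 tertiary allylic alcohol
Product: 14 (4R,5S)-3-[(4-methoxybenzyloxy)methyl]-2,4-dimethyl-4-[(E)-prop-1-enyl]-5-(triethylsilyloxy)cyclohex-2-en-1-one (C12 ketone, C10=C11)
Conditions: pyridinium chlorochromate [pyH][CrO3Cl], NaOAc, 4 Å sieves, CH2Cl2, rt
Reagents that add atoms: none
Why: Dauben–Babler oxidative transposition, in which the tertiary allylic chromate ester shifts [3,3] to C12 and is oxidised there, placing oxygen at C12 and the tetrasubstituted alkene at C10=C11.

Step 10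
Reactants: 14 ring-A enone
Product: 16 ring-A enone with a hydroxymethyl group (C2) on C1, via aldehyde 15 (not isolated)
Conditions: O3, CH2Cl2–MeOH, −78 °C; PPh3; then EtOH, NaBH4, −78 °C
Reagents that add atoms: ozone [O-][O+]=O
Why: Ozonolysis cleaves the electron-rich propenyl alkene far faster than the tetrasubstituted enone, and borohydride at −78 °C reduces the aldehyde but not the conjugated ketone, giving the C2 alcohol needed as a directing group.

Step 11
Reactants: 16 enone alcohol
Product: 17 saturated ring-A ketone (10S,11R) with H-10 and H-11 cis to the C2 arm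
Conditions: H2 (1–5 bar), [Ir(cod)(PCy3)(py)]PF6 (10 mol%), CH2Cl2, rt
Reagents that add atoms: none
Why: Hydroxyl-directed hydrogenation, in which the homoallylic C2 hydroxyl binds the cationic iridium centre and both hydrogens are delivered syn to the face of C10=C11 that carries the C2 arm, setting C10 and C11 together (C9 arm and C20 methyl cis to the C15 methyl).

Step 12
Reactants: 17 saturated ketone
Product: 18 ring-A diol with (12S)-OH, cis to the C20 methyl and trans to C14–O
Conditions: LiBH(s-Bu)3, THF, −78 °C; NaOH, H2O2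
Reagents that add atoms: none
Why: Ketone reduction by a bulky trialkylborohydride; in the chair that avoids the 1,3-diaxial C15/C20 methyl pair the C9 arm is axial and blocks axial attack, so hydride should enter equatorially and give the axial C12 alcohol.

Step 13
Reactants: 18 diol
Product: 19 ring-A hydroxy aldehyde (C2 = CHO, C12–OH free)
Conditions: 2,2,6,6-tetramethylpiperidin-1-oxyl (TEMPO, 10 mol%), PhI(OAc)2, CH2Cl2, rt
Reagents that add atoms: none
Why: TEMPO-catalysed oxidation is selective for the primary over the hindered secondary alcohol and gives the non-enolisable C2 aldehyde.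

Step 14
Reactants: 19 hydroxy aldehyde
Product: 20 ring-A aldehyde with C12–OTBS
Conditions: t-BuMe2SiOTf, 2,6-lutidine, CH2Cl2, −78 → 0 °C
Reagents that add atoms: tert-butyldimethylsilyl triflate CC(C)(C)[Si](C)(C)OS(=O)(=O)C(F)(F)F
Why: Silylation with the triflate protects the hindered C12 hydroxyl as the robust ether that is kept until the last step.

Step 15
Reactants: 20 aldehyde; 21 5-bromopent-2-yne
Product: 23 C2 carbinols (mixture) bearing the C3–C5 pent-3-ynyl chain, via Grignard reagent 22 (not isolated)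
Conditions: 21, Mg, THF; then 20, −78 → 0 °C
Reagents that add atoms: magnesium [Mg] (stays in 22 only)
Why: Grignard addition forms C2–C3 and brings in a methyl-capped alkyne for the later metathesis; the α-quaternary aldehyde offers little facial bias, so the mixture is corrected in the next two steps.

Step 16
Reactants: 23 carbinol mixture
Product: 24 C2 ketone
Conditions: Dess–Martin periodinane, NaHCO3, CH2Cl2, rt
Reagents that add atoms: none
Why: Dess–Martin oxidation removes the uncontrolled C2 centre.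

Step 17
Reactants: 24 ketone
Product: 25 (2R)-carbinol
Conditions: (S)-1-methyl-3,3-diphenyltetrahydro-1H,3H-pyrrolo[1,2-c][1,3,2]oxazaborole ((S)-Me-CBS, 0.2 equiv), catecholborane, toluene, −78 → −40 °C
Reagents that add atoms: none
Why: Corey–Bakshi–Shibata reduction; with quaternary C1 as the large and the CH2 chain as the small group the (S)-catalyst should deliver hydride to the face giving the (2R) alcohol, the sense in which it reduces pinacolone to the (R) alcohol.

Step 18
Reactants: 25 carbinol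
Product: 26 (2R)-triethylsilyl ether
Conditions: Et3SiOTf, 2,6-lutidine, CH2Cl2, −78 °C
Reagents that add atoms: triethylsilyl triflate CC[Si](CC)(CC)OS(=O)(=O)C(F)(F)F
Why: Silyl ether formation masks C2–OH with the group later exchanged for acetate.

Step 19
Reactants: 26 PMB ether
Product: 27 C9 primary alcohol
Conditions: DDQ, CH2Cl2–pH 7 buffer, 0 °C
Reagents that add atoms: none
Why: Oxidative cleavage of the 4-methoxybenzyl ether (hydride abstraction, hydrolysis of the oxocarbenium ion) frees C9–OH without touching the silyl ethers or the alkyne.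

Step 20
Reactants: 27 alcohol
Product: 28 C9 aldehyde
Conditions: Dess–Martin periodinane, NaHCO3, CH2Cl2, 0 °C
Reagents that add atoms: none
Why: Buffered Dess–Martin oxidation gives the aldehyde without epimerising the adjacent C10 centre.

Step 21
Reactants: 29 propargyl alcohol
Product: 31 (E)-3-iodo-2-methylprop-2-en-1-ol, via alkenylalane 30 (not isolated)
Conditions: Me3Al, Cp2ZrCl2 (25 mol%), CH2Cl2, 0 °C → rt; I2, THF, −30 °C
Reagents that add atoms: trimethylaluminium C[Al](C)C (methyl = C18; aluminium stays in 30 only); iodine II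
Why: Zirconium-catalysed carboalumination (Negishi) adds methyl and aluminium syn with aluminium at the terminus, and iodinolysis with retention gives the E alkenyl iodide that carries C8, C17, C18 and C19.

Step 22
Reactants: 31 iodo alcohol; 32 1-bromobut-2-yne
Product: 33 (E)-1-iodo-2-methyl-3-(but-2-ynyloxy)prop-1-ene
Conditions: NaH, THF, 0 °C; 32, Bu4NI (cat.), rt
Reagents that add atoms: none
Why: Williamson etherification joins C19–O to the propargylic C7 and so creates the allyl propargyl ether oxygen bridge.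

Step 23
Reactants: 28 aldehyde; 33 alkenyl iodide
Product: 35 C9 allylic alcohol (C9 as in the target, E alkene), via alkenylchromium reagent 34 (not isolated)
Conditions: CrCl2 (4 equiv), NiCl2 (2 mol%), DMSO, rt
Reagents that add atoms: chromium dichloride Cl[Cr]Cl (chromium stays in 34 only)
Why: Nozaki–Hiyama–Kishi coupling; the alkenylchromium species adds only to the aldehyde, and Felkin–Anh attack anti to the quaternary C1 (large group) past H-10 should set C9 with the target configuration while the E alkene is retained.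

Step 24
Reactants: 35 allylic alcohol
Product: 36 acyclic diyne with TES ethers at C2, C9 and C14
Conditions: Et3SiOTf, 2,6-lutidine, CH2Cl2, −78 °C
Reagents that add atoms: triethylsilyl triflate CC[Si](CC)(CC)OS(=O)(=O)C(F)(F)F
Why: Silyl ether formation protects the C9 allylic hydroxyl.

Step 25
Reactants: 36 diyne
Product: 37 13-membered allyl propargyl ether fused to ring A
Conditions: Mo(≡CC6H4OMe-4)(OSiPh3)3 (5 mol%), 5 Å sieves, toluene (2 mM), 80 °C
Reagents that add atoms: none
Why: Ring-closing alkyne metathesis joins the two methyl-capped alkynes into C5≡C6 with loss of volatile but-2-yne and closes the 13-membered ring without touching the alkene.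

Step 26
Reactants: 37 13-membered ether
Product: 38 cyclodec-5-yn-7-ol with an isopropenyl group on C8
Conditions: n-BuLi (1.3 equiv), THF, −78 → −30 °C; H2O
Reagents that add atoms: none
Why: n-BuLi removes a C7 proton, which is propargylic and α to oxygen, and the carbanion attacks C8 through a five-membered envelope transition state while the O–C19 bond breaks, so that C19=C17 becomes the isopropenyl alkene and oxygen the C7 alkoxide. This is a [2,3]-Wittig rearrangement run as a ring contraction, the reaction type established for 13-membered allyl propargyl ethers giving cyclodec-5-yn-7-ols. The ten-membered carbocycle (C1–C10) closes by suprafacial C7–C8 bonding across the existing 13-membered ring, a transannular sigmatropic closure and not an end-to-end cyclisation, which avoids most of the entropic cost of medium-ring formation. C8 is controlled by C9: allylic 1,3-strain with the C18 methyl holds H-9 in the alkene plane, the silyloxy group covers one face and the ring chain (C10) lies on the other, so C7, which is tied to that chain, should bond to the face anti to the silyloxy group. C7 is set relative to C8 by the E geometry of the C8=C17 alkene with the alkynyl group exo on the envelope (anti product). The step needs deprotonation at C7 and not at allylic C19, and [2,3] and not [1,2] migration; the alkyne secures the first by acidifying C7 and the low temperature the second.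

Step 27
Reactants: 38 cyclodecynol
Product: 40 C7,C19-diol (C17 epimers), via alkylborane 39 (not isolated)
Conditions: 9-borabicyclo[3.3.1]nonane (2.5 equiv), THF, 0 °C → rt; NaOH, H2O2, 0 °C
Reagents that add atoms: hydrogen peroxide OO; 9-borabicyclo[3.3.1]nonane [H]B1C2CCCC1CCC2 (boron stays in 39 only)
Why: Hydroboration–oxidation; the borane adds to the 1,1-disubstituted alkene far faster than to the internal alkyne and places boron on terminal C19.

Step 28
Reactants: 40 diol
Product: 42 saturated γ-lactone (C7–O–C19), via lactol 41 (not isolated)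
Conditions: TEMPO (20 mol%), PhI(OAc)2 (2.5 equiv), CH2Cl2, rt
Reagents that add atoms: none
Why: TEMPO-catalysed oxidative lactonisation; the primary alcohol gives the aldehyde, C7–OH closes the five-membered lactol (5-exo-trig) and further oxidation gives the γ-lactone ring.

Step 29
Reactants: 42 lactone
Product: 44 butenolide (C8=C17), via selenide 43 (not isolated)
Conditions: LiN(i-Pr)2, THF, −78 °C; PhSeBr; then H2O2, CH2Cl2, 0 °C
Reagents that add atoms: benzeneselenenyl bromide Br[Se]c1ccccc1 (selenium stays in 43 only)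
Why: Selenoxide elimination; the lactone enolate is selenenylated at C17 anti to the C9 branch and hence syn to H-8, and syn elimination towards H-8 gives the endocyclic butenolide, erasing C8 and C17 while C7 stays untouched under the base-free oxidation.

Step 30
Reactants: 44 butenolide
Product: 45 (E)-ene-diol (C7–OH, C19–OH, C8=C17)
Conditions: i-Bu2AlH (4 equiv), CH2Cl2, −78 → 0 °C; potassium sodium tartrate (aq)
Reagents that add atoms: none
Why: Exhaustive 1,2-hydride reduction of the butenolide through the lactol gives the open ene-diol, in which C7 again bears a free hydroxyl and can adopt the strain-minimised rotamer.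

Step 31
Reactants: 45 ene-diol
Product: 46 8,17-epoxy diol
Conditions: VO(acac)2 (5 mol%), t-BuOOH, CH2Cl2, 0 °C
Reagents that add atoms: tert-butyl hydroperoxide CC(C)(C)OO
Why: Hydroxyl-directed epoxidation by the vanadium-bound peroxide; allylic 1,3-strain with C19 and C18 holds H-7 and H-9 in the alkene plane, which puts O-7 and O-9 on one face and the ring on the other, so oxygen should add to the face that gives C8–O cis to both C7–O and C9–O as in the target.

Step 32
Reactants: 46 epoxy diol
Product: 48 8,17-epoxy γ-lactone, via epoxy lactol 47 (not isolated)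
Conditions: TEMPO (20 mol%), PhI(OAc)2 (2.5 equiv), CH2Cl2, rt
Reagents that add atoms: none
Why: TEMPO-catalysed oxidative lactonisation re-forms the γ-lactone ring (aldehyde, 5-exo-trig lactol, lactone) with the epoxide intact.

Step 33
Reactants: 48 epoxy lactone
Product: 50 (17R)-8-hydroxy γ-lactone, via C17 epimer mixture 49 (not isolated)
Conditions: SmI2, HMPA, Me2NCH2CH2OH, THF, −78 °C; then DBU (cat.), CH2Cl2, rt
Reagents that add atoms: none
Why: Samarium diiodide reduction of the α,β-epoxy lactone cleaves only the C17–O bond and leaves the tertiary C8 alcohol with its configuration, and amidine-catalysed equilibration of the protonated enolate should place the C18 methyl trans to the bulky C9 branch.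

Step 34
Reactants: 50 hydroxy lactone
Product: 52 C5 alkenyl iodide (ring-cis alkene), via alkenylzirconocene 51 (not isolated)
Conditions: Cp2Zr(H)Cl (2.5 equiv), THF, rt; I2, 0 °C
Reagents that add atoms: iodine II; zirconocene chloride hydride [H][Zr](Cl)(C1C=CC=C1)C1C=CC=C1 (zirconium stays in 51 only)
Why: Hydrozirconation–iodination; Zr–H adds syn with zirconium at the less hindered alkyne carbon C5, distal to the branched C7, and iodinolysis proceeds with retention.

Step 35
Reactants: 52 alkenyl iodide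
Product: 53 C5 methyl ester ((5E)-enoate)
Conditions: Pd(PPh3)4 (10 mol%), CO (1 atm), MeOH, Et3N, DMF, 45 °C
Reagents that add atoms: carbon monoxide [C-]#[O+]; methanol CO
Why: Palladium-catalysed methoxycarbonylation (oxidative addition into C–I, CO insertion, methanolysis) replaces iodine by the ester with retention of alkene geometry.

Step 36
Reactants: 53 tris-TES ether
Product: 54 2,9,14-triol with C12–OTBS
Conditions: HF·pyridine, pyridine, THF, 0 °C
Reagents that add atoms: none
Why: Buffered fluoride desilylation removes the three triethylsilyl ethers much faster than the hindered secondary tert-butyldimethylsilyl ether.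

Step 37
Reactants: 54 triol
Product: 55 2,9,14-triacetate with C12–OTBS
Conditions: Ac2O, pyridine, DMAP (cat.), CH2Cl2, 0 °C → rt
Reagents that add atoms: acetic anhydride CC(=O)OC(C)=O
Why: Acylation of the three secondary hydroxyls; the tertiary C8 alcohol is too hindered to react under these conditions.

Step 38
Reactants: 55 silyl ether
Product: 56 CNP0233742.2, (1S,2R,5E,7S,8S,9R,10S,11R,12S,14S,17R)
Conditions: HF·pyridine, THF, rt
Reagents that add atoms: none
Why: Fluoride cleavage of the last silyl ether frees the C12 hydroxyl.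

**Compound list**

1 | 2-methylcyclohexane-1,3-dione | CC1C(=O)CCCC1=O | starting material
2 | allyl bromide | C=CCBr | starting material
3 | 2-allyl-2-methylcyclohexane-1,3-dione | C=CCC1(C)C(=O)CCCC1=O | intermediate
4 | (2S,3S)-2-allyl-3-hydroxy-2-methylcyclohexan-1-one | O=C1CCC[C@H](O)[C@]1(C)CC=C | intermediate
5 | (2S,3S)-2-allyl-2-methyl-3-(triethylsilyloxy)cyclohexan-1-one | O=C1CCC[C@H](O[Si](CC)(CC)CC)[C@]1(C)CC=C | intermediate
6 | (2S,3S)-2-methyl-2-[(E)-prop-1-enyl]-3-(triethylsilyloxy)cyclohexan-1-one | O=C1CCC[C@H](O[Si](CC)(CC)CC)[C@]1(C)/C=C/C | intermediate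
7 | (2S,3S)-2,6-dimethyl-2-[(E)-prop-1-enyl]-3-(triethylsilyloxy)cyclohexan-1-one, C11 epimers | O=C1C(C)CC[C@H](O[Si](CC)(CC)CC)[C@]1(C)/C=C/C | intermediate
8 | trimethylsilyl enol ether of 7 (C10=C11) | C[Si](C)(C)OC1=C(C)CC[C@H](O[Si](CC)(CC)CC)[C@]1(C)/C=C/C | intermediate (not isolated)
9 | (5S,6S)-2,6-dimethyl-6-[(E)-prop-1-enyl]-5-(triethylsilyloxy)cyclohex-2-en-1-one | O=C1C(C)=CC[C@H](O[Si](CC)(CC)CC)[C@]1(C)/C=C/C | intermediate
10 | (tributylstannyl)methanol | CCCC[Sn](CCCC)(CCCC)CO | starting material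
11 | tributyl[(4-methoxybenzyloxy)methyl]stannane | CCCC[Sn](CCCC)(CCCC)COCc1ccc(OC)cc1 | intermediate
12 | [(4-methoxybenzyloxy)methyl]lithium | [Li]COCc1ccc(OC)cc1 | intermediate (not isolated)
13 | (5S,6S)-1-[(4-methoxybenzyloxy)methyl]-2,6-dimethyl-6-[(E)-prop-1-enyl]-5-(triethylsilyloxy)cyclohex-2-en-1-ol, C10 epimers | OC1(COCc2ccc(OC)cc2)C(C)=CC[C@H](O[Si](CC)(CC)CC)[C@]1(C)/C=C/C | intermediate
14 | (4R,5S)-3-[(4-methoxybenzyloxy)methyl]-2,4-dimethyl-4-[(E)-prop-1-enyl]-5-(triethylsilyloxy)cyclohex-2-en-1-one | O=C1C[C@H](O[Si](CC)(CC)CC)[C@](C)(/C=C/C)C(COCc2ccc(OC)cc2)=C1C | intermediate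
15 | 4-formyl analogue of 14 (C2 aldehyde) | O=C1C[C@H](O[Si](CC)(CC)CC)[C@](C)(C=O)C(COCc2ccc(OC)cc2)=C1C | intermediate (not isolated)
16 | 4-(hydroxymethyl) analogue of 14 (C2 alcohol) | O=C1C[C@H](O[Si](CC)(CC)CC)[C@](C)(CO)C(COCc2ccc(OC)cc2)=C1C | intermediate
17 | saturated ring-A ketone, (10S,11R), H-10 and H-11 cis to the C2 arm | O=C1C[C@H](O[Si](CC)(CC)CC)[C@](C)(CO)[C@@H](COCc2ccc(OC)cc2)[C@H]1C | intermediate
18 | ring-A diol, (12S)-OH trans to C14–OTES | O[C@H]1C[C@H](O[Si](CC)(CC)CC)[C@](C)(CO)[C@@H](COCc2ccc(OC)cc2)[C@H]1C | intermediate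
19 | ring-A C2 aldehyde with free C12–OH | O[C@H]1C[C@H](O[Si](CC)(CC)CC)[C@](C)(C=O)[C@@H](COCc2ccc(OC)cc2)[C@H]1C | intermediate
20 | ring-A C2 aldehyde with C12–OTBS | CC(C)(C)[Si](C)(C)O[C@H]1C[C@H](O[Si](CC)(CC)CC)[C@](C)(C=O)[C@@H](COCc2ccc(OC)cc2)[C@H]1C | intermediate
21 | 5-bromopent-2-yne | CC#CCCBr | starting material
22 | pent-3-ynylmagnesium bromide | CC#CCC[Mg]Br | intermediate (not isolated)
23 | C2 carbinols (epimers) with pent-3-ynyl chain | CC(C)(C)[Si](C)(C)O[C@H]1C[C@H](O[Si](CC)(CC)CC)[C@](C)(C(O)CCC#CC)[C@@H](COCc2ccc(OC)cc2)[C@H]1C | intermediate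
24 | C2 ketone | CC(C)(C)[Si](C)(C)O[C@H]1C[C@H](O[Si](CC)(CC)CC)[C@](C)(C(=O)CCC#CC)[C@@H](COCc2ccc(OC)cc2)[C@H]1C | intermediate
25 | (2R)-carbinol | CC(C)(C)[Si](C)(C)O[C@H]1C[C@H](O[Si](CC)(CC)CC)[C@](C)([C@H](O)CCC#CC)[C@@H](COCc2ccc(OC)cc2)[C@H]1C | intermediate
26 | (2R)-triethylsilyl ether, C9–OPMB | CC(C)(C)[Si](C)(C)O[C@H]1C[C@H](O[Si](CC)(CC)CC)[C@](C)([C@H](O[Si](CC)(CC)CC)CCC#CC)[C@@H](COCc2ccc(OC)cc2)[C@H]1C | intermediate
27 | C9 primary alcohol | CC(C)(C)[Si](C)(C)O[C@H]1C[C@H](O[Si](CC)(CC)CC)[C@](C)([C@H](O[Si](CC)(CC)CC)CCC#CC)[C@@H](CO)[C@H]1C | intermediate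
28 | C9 aldehyde | CC(C)(C)[Si](C)(C)O[C@H]1C[C@H](O[Si](CC)(CC)CC)[C@](C)([C@H](O[Si](CC)(CC)CC)CCC#CC)[C@@H](C=O)[C@H]1C | intermediate
29 | propargyl alcohol | C#CCO | starting material
30 | (E)-[3-(dimethylalumanyloxy)-2-methylprop-1-enyl]dimethylalumane | C[Al](C)OC/C(C)=C/[Al](C)C | intermediate (not isolated)
31 | (E)-3-iodo-2-methylprop-2-en-1-ol | OC/C(C)=C/I | intermediate
32 | 1-bromobut-2-yne | CC#CCBr | starting material
33 | (E)-1-iodo-2-methyl-3-(but-2-ynyloxy)prop-1-ene | CC#CCOC/C(C)=C/I | intermediate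
34 | (E)-[3-(but-2-ynyloxy)-2-methylprop-1-enyl]chromium dichloride | CC#CCOC/C(C)=C/[Cr](Cl)Cl | intermediate (not isolated)
35 | C9 allylic alcohol, C9 as in the target, (E)-C8=C17 | CC(C)(C)[Si](C)(C)O[C@H]1C[C@H](O[Si](CC)(CC)CC)[C@](C)([C@H](O[Si](CC)(CC)CC)CCC#CC)[C@@H]([C@@H](O)/C=C(\C)COCC#CC)[C@H]1C | intermediate
36 | acyclic diyne, TES at O2, O9, O14, TBS at O12 | CC(C)(C)[Si](C)(C)O[C@H]1C[C@H](O[Si](CC)(CC)CC)[C@](C)([C@H](O[Si](CC)(CC)CC)CCC#CC)[C@@H]([C@@H](O[Si](CC)(CC)CC)/C=C(\C)COCC#CC)[C@H]1C | intermediate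
37 | 13-membered C7–O–C19 allyl propargyl ether fused to ring A | C1#CCOC/C(C)=C/[C@H](O[Si](CC)(CC)CC)[C@H]2[C@@H](C)[C@@H](O[Si](C)(C)C(C)(C)C)C[C@H](O[Si](CC)(CC)CC)[C@]2(C)[C@H](O[Si](CC)(CC)CC)CC1 | intermediate
38 | cyclodec-5-yn-7-ol with C8 isopropenyl (7,8-anti) | C1#C[C@H](O)[C@@H](C(C)=C)[C@H](O[Si](CC)(CC)CC)[C@H]2[C@@H](C)[C@@H](O[Si](C)(C)C(C)(C)C)C[C@H](O[Si](CC)(CC)CC)[C@]2(C)[C@H](O[Si](CC)(CC)CC)CC1 | intermediate
39 | C19 alkylborane / C7 borinate of 38 | C1#C[C@H](OB3C4CCCC3CCC4)[C@@H](C(C)CB5C6CCCC5CCC6)[C@H](O[Si](CC)(CC)CC)[C@H]2[C@@H](C)[C@@H](O[Si](C)(C)C(C)(C)C)C[C@H](O[Si](CC)(CC)CC)[C@]2(C)[C@H](O[Si](CC)(CC)CC)CC1 | intermediate (not isolated)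
40 | C7,C19-diol, C17 epimers | C1#C[C@H](O)[C@@H](C(C)CO)[C@H](O[Si](CC)(CC)CC)[C@H]2[C@@H](C)[C@@H](O[Si](C)(C)C(C)(C)C)C[C@H](O[Si](CC)(CC)CC)[C@]2(C)[C@H](O[Si](CC)(CC)CC)CC1 | intermediate
41 | C19 lactol | C1#C[C@@H]2OC(O)C(C)[C@H]2[C@H](O[Si](CC)(CC)CC)[C@H]3[C@@H](C)[C@@H](O[Si](C)(C)C(C)(C)C)C[C@H](O[Si](CC)(CC)CC)[C@]3(C)[C@H](O[Si](CC)(CC)CC)CC1 | intermediate (not isolated)
42 | saturated γ-lactone, C17 epimers | C1#C[C@@H]2OC(=O)C(C)[C@H]2[C@H](O[Si](CC)(CC)CC)[C@H]3[C@@H](C)[C@@H](O[Si](C)(C)C(C)(C)C)C[C@H](O[Si](CC)(CC)CC)[C@]3(C)[C@H](O[Si](CC)(CC)CC)CC1 | intermediate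
43 | C17 phenylselenide of 42 | C1#C[C@@H]2OC(=O)C(C)([Se]c4ccccc4)[C@H]2[C@H](O[Si](CC)(CC)CC)[C@H]3[C@@H](C)[C@@H](O[Si](C)(C)C(C)(C)C)C[C@H](O[Si](CC)(CC)CC)[C@]3(C)[C@H](O[Si](CC)(CC)CC)CC1 | intermediate (not isolated)
44 | butenolide (C8=C17) | C1#C[C@@H]2OC(=O)C(C)=C2[C@H](O[Si](CC)(CC)CC)[C@H]3[C@@H](C)[C@@H](O[Si](C)(C)C(C)(C)C)C[C@H](O[Si](CC)(CC)CC)[C@]3(C)[C@H](O[Si](CC)(CC)CC)CC1 | intermediate
45 | (E)-ene-diol (C7–OH, C19–OH) | C1#C[C@H](O)/C(=C(/C)CO)[C@H](O[Si](CC)(CC)CC)[C@H]2[C@@H](C)[C@@H](O[Si](C)(C)C(C)(C)C)C[C@H](O[Si](CC)(CC)CC)[C@]2(C)[C@H](O[Si](CC)(CC)CC)CC1 | intermediate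
46 | 8,17-epoxy diol | C1#C[C@H](O)[C@]3(O[C@@]3(C)CO)[C@H](O[Si](CC)(CC)CC)[C@H]2[C@@H](C)[C@@H](O[Si](C)(C)C(C)(C)C)C[C@H](O[Si](CC)(CC)CC)[C@]2(C)[C@H](O[Si](CC)(CC)CC)CC1 | intermediate
47 | 8,17-epoxy lactol | C1#C[C@@H]2OC(O)[C@]4(C)O[C@]24[C@H](O[Si](CC)(CC)CC)[C@H]3[C@@H](C)[C@@H](O[Si](C)(C)C(C)(C)C)C[C@H](O[Si](CC)(CC)CC)[C@]3(C)[C@H](O[Si](CC)(CC)CC)CC1 | intermediate (not isolated)
48 | 8,17-epoxy γ-lactone | C1#C[C@@H]2OC(=O)[C@]4(C)O[C@]24[C@H](O[Si](CC)(CC)CC)[C@H]3[C@@H](C)[C@@H](O[Si](C)(C)C(C)(C)C)C[C@H](O[Si](CC)(CC)CC)[C@]3(C)[C@H](O[Si](CC)(CC)CC)CC1 | intermediate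
49 | 8-hydroxy γ-lactone, C17 epimers | C1#C[C@@H]2OC(=O)C(C)[C@@]2(O)[C@H](O[Si](CC)(CC)CC)[C@H]3[C@@H](C)[C@@H](O[Si](C)(C)C(C)(C)C)C[C@H](O[Si](CC)(CC)CC)[C@]3(C)[C@H](O[Si](CC)(CC)CC)CC1 | intermediate (not isolated)
50 | (17R)-8-hydroxy γ-lactone, C5≡C6 | C1#C[C@@H]2OC(=O)[C@H](C)[C@@]2(O)[C@H](O[Si](CC)(CC)CC)[C@H]3[C@@H](C)[C@@H](O[Si](C)(C)C(C)(C)C)C[C@H](O[Si](CC)(CC)CC)[C@]3(C)[C@H](O[Si](CC)(CC)CC)CC1 | intermediate
51 | C5 alkenylzirconocene chloride, O8 zirconium alkoxide | Cl[Zr](C4C=CC=C4)(C5C=CC=C5)/C1=C/[C@@H]2OC(=O)[C@H](C)[C@@]2(O[Zr](Cl)(C6C=CC=C6)C7C=CC=C7)[C@H](O[Si](CC)(CC)CC)[C@H]3[C@@H](C)[C@@H](O[Si](C)(C)C(C)(C)C)C[C@H](O[Si](CC)(CC)CC)[C@]3(C)[C@H](O[Si](CC)(CC)CC)CC1 | intermediate (not isolated)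
52 | C5 alkenyl iodide | I/C1=C/[C@@H]2OC(=O)[C@H](C)[C@@]2(O)[C@H](O[Si](CC)(CC)CC)[C@H]3[C@@H](C)[C@@H](O[Si](C)(C)C(C)(C)C)C[C@H](O[Si](CC)(CC)CC)[C@]3(C)[C@H](O[Si](CC)(CC)CC)CC1 | intermediate
53 | C5 methyl ester, tris-TES, 12-TBS | COC(=O)/C1=C/[C@@H]2OC(=O)[C@H](C)[C@@]2(O)[C@H](O[Si](CC)(CC)CC)[C@H]3[C@@H](C)[C@@H](O[Si](C)(C)C(C)(C)C)C[C@H](O[Si](CC)(CC)CC)[C@]3(C)[C@H](O[Si](CC)(CC)CC)CC1 | intermediate
54 | 2,9,14-triol, 12-TBS | COC(=O)/C1=C/[C@@H]2OC(=O)[C@H](C)[C@@]2(O)[C@H](O)[C@H]3[C@@H](C)[C@@H](O[Si](C)(C)C(C)(C)C)C[C@H](O)[C@]3(C)[C@H](O)CC1 | intermediate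
55 | 2,9,14-triacetate, 12-TBS | COC(=O)/C1=C/[C@@H]2OC(=O)[C@H](C)[C@@]2(O)[C@H](OC(C)=O)[C@H]3[C@@H](C)[C@@H](O[Si](C)(C)C(C)(C)C)C[C@H](OC(C)=O)[C@]3(C)[C@H](OC(C)=O)CC1 | intermediate
56 | CNP0233742.2 | COC(=O)/C1=C/[C@@H]2OC(=O)[C@H](C)[C@@]2(O)[C@H](OC(C)=O)[C@H]2[C@@H](C)[C@@H](O)C[C@H](OC(C)=O)[C@]2(C)[C@H](OC(C)=O)CC1 | target

**Count and risks**

Total steps: 38. Longest linear sequence: 35 steps (1–6, 8–20, 23–38) from 2-methylcyclohexane-1,3-dione; steps 7, 21 and 22 are side branches.

Step 11. Hydrogen delivery to the hindered, electron-poor tetrasubstituted enone may be slow or not face-selective, and the product ketone may lose the C11 configuration by enolisation. Fallback from 16 to 18: Luche reduction of 16 (NaBH4, CeCl3·7H2O, MeOH, −78 °C) should give the 12-epi allylic diol F1, with the C12 hydroxyl cis to C14–O and to the C2 arm (axial attack, as carvone gives cis-carveol). This allylic hydroxyl is the classical anchor for [Ir(cod)(PCy3)(py)]PF6 and the alkene is now electron-rich, so hydrogenation should give the saturated 12-epi diol F2 with H-10 and H-11 on the required face. Dess–Martin oxidation of both hydroxyls gives the keto aldehyde F3, and LiBH(s-Bu)3 reduces both carbonyls (C12 as in step 12) to rejoin at 18.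

Step 34. Zr–H may attack the lactone carbonyl, or place zirconium partly on C6, where β-elimination of the C7 carboxylate would open the lactone. Fallback from 50 to 53, bypassing 52: metal-free hydroboration with pinacolborane catalysed by dicyclohexylborane (THF, rt; syn addition, boron on the less hindered C5, lactone inert) gives the alkenylboronate F4. Palladium-catalysed oxidative methoxycarbonylation (Pd(OAc)2, PPh3, p-benzoquinone, CO, MeOH, rt) then converts C–B into the ester with retention.

Step 26. Facial discrimination at C8 and the choice between the two C7 hydrogens rests on substrate bias alone and may be incomplete, and [1,2]-shift or deprotonation at C19 may compete. Fallback from 37 to 38, making no new compound (F0): deprotonation with the matched enantiomer of lithium bis(1-phenylethyl)amide (THF, −78 °C) puts the choice of C7 hydrogen under reagent control, a known way to run [2,3]-Wittig ring contractions of 13-membered propargylic ethers. Only C7 has to be right, since C8 is erased in step 29.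

Further compounds
F1 | step 11 | 12-epi allylic diol from 16 (C12–OH cis to C14–OTES, C10=C11) | O[C@@H]1C[C@H](O[Si](CC)(CC)CC)[C@](C)(CO)C(COCc2ccc(OC)cc2)=C1C
F2 | step 11 | saturated 12-epi diol (H-10, H-11 cis to the C2 arm) | O[C@@H]1C[C@H](O[Si](CC)(CC)CC)[C@](C)(CO)[C@@H](COCc2ccc(OC)cc2)[C@H]1C
F3 | step 11 | ring-A keto aldehyde (C12 ketone, C2 aldehyde) | O=C1C[C@H](O[Si](CC)(CC)CC)[C@](C)(C=O)[C@@H](COCc2ccc(OC)cc2)[C@H]1C
F4 | step 34 | C5 alkenyl pinacol boronate of 50 | CC1(C)OB(OC1(C)C)/C2=C/[C@@H]3OC(=O)[C@H](C)[C@@]3(O)[C@H](O[Si](CC)(CC)CC)[C@H]4[C@@H](C)[C@@H](O[Si](C)(C)C(C)(C)C)C[C@H](O[Si](CC)(CC)CC)[C@]4(C)[C@H](O[Si](CC)(CC)CC)CC2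
F0 | step 26 | none | none
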